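Readings and results are simulated from invented constants; noise was put on by code.

32.1 % is the excess of left-handed product over right-handed product pooled over the two earliest gamma readings, against 14.8 % over the two latest, and that fall is the number to follow here.

| setting | epsilon | gamma | Tuesday's | Wednesday's | Saturday's |
|---|---|---|---|---|---|
| left-handed substrate | 0.80 M | 0.80 M | 0.80 M | 0.80 M | 0.80 M |
| right-handed substrate | 0.80 M | 0.80 M | 0.80 M | 0.80 M | 0.80 M |
| partner | 1.1 equiv | 1.7 equiv | 2.20 equiv | 2.20 equiv | 2.20 equiv |
| temperature | 2 °C | 19 °C |  | −5 °C | 25 °C |
| remark | run made earlier | run made earlier | at −5 °C until 6.0 min, from then on at 25 °C |  |  |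
| time |  |  | 20 min | 20 min | 20 min |

| run | time / min | left-handed product / % | right-handed product / % |
|---|---|---|---|
| epsilon | 1.33 | 3 | 2 |
| epsilon | 2.50 | 9 | 0 |
| epsilon | 5.00 | 9 | 4 |
| epsilon | 8.00 | 13 | 10 |
| epsilon | 15.0 | 17 | 12 |
| gamma | 0.417 | 14 | 4 |
| gamma | 1.33 | 21 | 14 |
| gamma | 2.50 | 29 | 18 |
| gamma | 4.00 | 27 | 24 |
| gamma | 5.00 | 35 | 22 |

(standard deviation of a reading: 2 percentage points)

1. the flask with the highest excess of left-handed product over right-handed product ("all alike" if they lie within 1.5 percentage points) (Tuesday's / Wednesday's / Saturday's / all alike)
2. excess of left-handed product over right-handed product at the end, Tuesday's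
3. excess of left-handed product over right-handed product at the end, Wednesday's
4. excess of left-handed product over right-handed product at the end, Saturday's

- partner is single-handed; left-handed substrate and right-handed substrate are mirror images of each other, charged as a racemate, each of them at the stated concentration
- an excess is the difference of the two amounts in percent of their sum
- an excess is below zero if the other one leads
- the handed part of partner does not stay in what it makes, so the products of the two hands are mirror images too

Take first the main steps by themselves: partner turns each substrate into its product, left-handed substrate the quicker. The first epsilon readings, pooled, then give a kinetic excess of 55.6 %, a rough reading on small amounts with a scatter of 2 percentage points. Add second a loss of partner: the gamma total reaches 47.0 % by 2.50 min but just 57.0 % by 5.00 min, and such a levelling freezes an excess without lowering it. Yet the gamma excess falls. Faster use of left-handed substrate lowers an excess as conversion rises, and an interconversion of the products, the third addition, would lower it too; these readings do not part the two. They are mirror images, so it ends at zero excess. Charging the whole gamma fall to it, over 3.63 min, credits it with the share of conversion as well, so the loss rate λ of 0.213 /min is an upper estimate and H = 3.25 min a lower one, H being the half-life of the excess: the time in which interconversion halves any excess standing.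

Making per equivalent of partner runs 5.92 times faster in gamma than in epsilon. If H scales likewise, it is 19.3 min at 2 °C. The crossing between kinetic and thermodynamic control lies where the run time equals H. Wednesday's is colder than epsilon, so its 20 min is about one H or less, and this reckoning, which leaves aside the lowering by conversion, puts its excess between 27.8 % and 55.6 %. Saturday's is warmer than gamma and spans 6.15 gamma half-lives by this lower H, Tuesday's 4.30 after its change, so both should lie near zero if interconversion carries the gamma fall.

The forecast gave 14 % for Tuesday's, 22 % for Wednesday's and 14 % for Saturday's, with Wednesday's highest: “Selectivity kL/kR is about 1.75 in both runs, with no resolvable temperature dependence.” It names the same flask as this reckoning, but its Wednesday's figure lies lower than this range and its warm flasks stand above zero.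

The simulation gives −0.0801 % for Tuesday's, 33.5 % for Wednesday's and −0.0189 % for Saturday's, so Wednesday's leads.

    left-handed product ⇌ right-handed product (k = 0.00332 /s, Ea = 75.0 kJ/mol)
    right-handed substrate ⇌ achiral form (K = 1.59, k = 2.50 × 10⁻⁴ /s, Ea = 96.0 kJ/mol, ΔH = −7.00 kJ/mol)
    partner + left-handed substrate → left-handed product (k = 0.0161 /M/s, Ea = 71.0 kJ/mol)
    partner → decomposed reagent (k = 0.00317 /s, Ea = 76.0 kJ/mol)
    partner + right-handed substrate → right-handed product (k = 0.00586 /M/s, Ea = 74.0 kJ/mol)
    left-handed substrate ⇌ achiral form (K = 1.59, k = 2.50 × 10⁻⁴ /s, Ea = 96.0 kJ/mol, ΔH = −7.00 kJ/mol)
    (constants at 25 °C)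

In Wednesday's the relaxation half-life of the two products by this step, both ways together, is 51.3 min, longer than the reckoned bound, so 20 min is 0.390 of it. Saturday's, at 6.15 gamma half-lives of 3.25 min, ends at −0.0189 %. A repeat of Wednesday's at −20 °C is colder still, so the same reckoning puts H beyond 19.3 min again and the excess in the same range. That neighbour ends at 51.2 %, higher than Wednesday's, with 82 % of its charged left-handed substrate still there.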